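**Retrosynthetic overview**
1. Target 10 ⇐ allyl ester 9 (deallylation) ⇐ 6β-alcohol 8 (acetylation) ⇐ 6-ketone 7 (hydride from the α-face sets C6).
2. 7 ⇐ dienol isovalerate 6 by an anodic 1,2-acyloxy shift, which makes the C7–O bond, sets C7 and leaves the alkene at C8=C9 (key step).
3. 6 ⇐ 7-en-6-one 5 (dienol acylation) ⇐ 7-ene 4 (allylic oxidation at C6) ⇐ tertiary alcohol 3 (dehydration).
4. 3 ⇐ ketol 2 (Horner–Wadsworth–Emmons adds C14–C15 as the E-enoate) ⇐ (−)-sclareol 1 (side-chain degradation).
5. No ring is formed: rings A and B with C5 and C10 come intact from sclareol, and ring B is only re-functionalised (C8, then C6, then C7).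

Assumption: labdane numbering is used throughout; (−)-sclareol is the only chiral input and all reagents are achiral and commercial.

**Route**

Step 1
Reactants: 1 (−)-sclareol
Product: 2 8α-hydroxy-14,15-dinorlabdan-13-one
Conditions: KMnO4 (4 equiv), acetone/H2O, 0 °C to rt
Reagents that add atoms: none
Why: Permanganate cleaves the vinyl group and the resulting tertiary α-hydroxy acid is decarboxylated oxidatively (the classical side-chain degradation of sclareol), so C13 becomes the methyl ketone and C5 and C10 are untouched.

Step 2
Reactants: 2 8α-hydroxy-14,15-dinorlabdan-13-one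
Product: 3 allyl (13E)-8α-hydroxylabd-13-en-15-oate
Conditions: allyl diethylphosphonoacetate (2.5 equiv), NaH (2.4 equiv), THF, 0 to 65 °C; E isomer isolated by chromatography
Reagents that add atoms: allyl diethylphosphonoacetate, C=CCOC(=O)CP(=O)(OCC)OCC
Why: Horner–Wadsworth–Emmons olefination of the methyl ketone with the preformed phosphonate anion (no free NaH, so the tertiary alcohol is not deprotonated) gives the trisubstituted enoate with an expected E:Z of about 5:1, and the Z isomer is removed.

Step 3
Reactants: 3 allyl (13E)-8α-hydroxylabd-13-en-15-oate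
Product: 4 allyl (13E)-labda-7,13-dien-15-oate
Conditions: p-TsOH·H2O (0.2 equiv), PhMe, 60 °C, stopped once the 8(17)-isomer is consumed; AgNO3–SiO2 chromatography
Reagents that add atoms: none
Why: Acid-catalysed E1 dehydration, in which the C8 cation loses the unhindered axial H-7α faster than the buried tertiary H-9 (the kinetic preference that gives α-ionone-type trisubstituted alkenes) and any exocyclic isomer is funnelled into 4 by reprotonation.

Step 4
Reactants: 4 allyl (13E)-labda-7,13-dien-15-oate
Product: 5 allyl (13E)-6-oxolabda-7,13-dien-15-oate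
Conditions: CrO3, 3,5-dimethylpyrazole (12 equiv each), CH2Cl2, −20 °C
Reagents that add atoms: chromium trioxide, O=[Cr](=O)=O
Why: Chromium trioxide–3,5-dimethylpyrazole allylic oxidation converts the ring methylene next to the vinylic CH (C6) into the conjugated ketone, as with 5-ene sterols giving 7-ketones, and leaves the electron-poor enoate and the allyl ester alone.

Step 5
Reactants: 5 allyl (13E)-6-oxolabda-7,13-dien-15-oate
Product: 6 allyl (13E)-6-(3-methylbutanoyloxy)labda-6,8,13-trien-15-oate
Conditions: isovaleric anhydride (4 equiv), p-TsOH·H2O (0.1 equiv), PhMe, 90 °C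
Reagents that add atoms: isovaleric anhydride, CC(C)CC(=O)OC(=O)CC(C)C
Why: Reversible acid-catalysed enol acylation gives the thermodynamic extended dienol ester (as for isophorone and 4-en-3-one steroids), with the new double bond in the tetrasubstituted 8,9-position and the trans ring fusion at C5 retained.

Step 6
Reactants: 6 allyl (13E)-6-(3-methylbutanoyloxy)labda-6,8,13-trien-15-oate
Product: 7 allyl (13E)-7α-(3-methylbutanoyloxy)-6-oxolabda-8,13-dien-15-oate
Conditions: graphite(+)/Pt(−), undivided cell, n-Bu4NBF4 (0.1 M), CH2Cl2/HFIP (4:1), 2,6-lutidine (2 equiv), H2O (5 equiv), 3 mA cm−2, 2.2 F mol−1, 0 °C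
Reagents that add atoms: water, O
Why: Proposed new method: anodic deconjugative 1,2-acyloxy shift of a dienol ester, in which one-electron oxidation of the 1-acyloxy-1,3-diene (the most electron-rich π-system; enoate and allyl ester are not oxidised) gives a radical cation whose ester carbonyl oxygen closes onto C7, the only diene carbon it can reach through a five-membered 1,3-dioxolan-2-ylium ring (C9 is out of reach and, being fully substituted and neopentylic, is also a poor site for outside nucleophiles), from the α-face because the β-face over C6/C7 is blocked by the axial C4β and C10 methyl groups; water then adds to the dioxolanylium carbon, the C6 radical collapses to the ketone and a second electron transfer releases the 7α-ester with the 8,9-alkene in place while the cathode evolves H2; the closest known reaction types are the anodic α-acetoxylation of enol acetates (Shono-type oxidation of enol esters) and the enol-ester-epoxide to α-acyloxy-ketone rearrangement, which moves the acyl group through the same kind of five-membered acyloxonium.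

Step 7
Reactants: 7 allyl (13E)-7α-(3-methylbutanoyloxy)-6-oxolabda-8,13-dien-15-oate
Product: 8 allyl (13E)-6β-hydroxy-7α-(3-methylbutanoyloxy)labda-8,13-dien-15-oate
Conditions: NaBH4, CeCl3·7H2O, MeOH/THF, −40 to −20 °C
Reagents that add atoms: none
Why: Luche-type borohydride reduction in which hydride attacks the C6 ketone from the α-face because the β-face is blocked by the syn-axial C4β and C10 methyl groups, giving the axial 6β-alcohol, whose trans-diaxial relation to the 7α-ester prevents acyl migration.

Step 8
Reactants: 8 allyl (13E)-6β-hydroxy-7α-(3-methylbutanoyloxy)labda-8,13-dien-15-oate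
Product: 9 allyl (13E)-6β-acetoxy-7α-(3-methylbutanoyloxy)labda-8,13-dien-15-oate
Conditions: Ac2O, DMAP, pyridine, 50 °C
Reagents that add atoms: acetic anhydride, CC(=O)OC(C)=O
Why: DMAP-catalysed acetylation of the hindered axial secondary alcohol proceeds with retention at C6 while the carboxyl group is masked as the allyl ester and the other esters are inert.

Step 9
Reactants: 9 allyl (13E)-6β-acetoxy-7α-(3-methylbutanoyloxy)labda-8,13-dien-15-oate
Product: 10 (13E)-6β-acetoxy-7α-(3-methylbutanoyloxy)labda-8,13-dien-15-oic acid
Conditions: Pd(PPh3)4 (5 mol%), morpholine (5 equiv), THF, rt; dilute aqueous citric acid wash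
Reagents that add atoms: none
Why: Tsuji–Trost deallylation, in which zerovalent palladium ionises only the unhindered allyl ester and morpholine traps the allyl group, so the acetate, the hindered allylic isovalerate, both alkenes and all stereocentres are untouched.

**Compound list**
1 | (−)-sclareol, (13R)-labd-14-ene-8α,13-diol | C=C[C@](C)(O)CC[C@@H]1[C@@]2(C)CCCC(C)(C)[C@@H]2CC[C@@]1(C)O | starting material
2 | 8α-hydroxy-14,15-dinorlabdan-13-one | CC(=O)CC[C@@H]1[C@@]2(C)CCCC(C)(C)[C@@H]2CC[C@@]1(C)O | intermediate
3 | allyl (13E)-8α-hydroxylabd-13-en-15-oate | C=CCOC(=O)/C=C(C)/CC[C@@H]1[C@@]2(C)CCCC(C)(C)[C@@H]2CC[C@@]1(C)O | intermediate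
4 | allyl (13E)-labda-7,13-dien-15-oate (H-9α) | C=CCOC(=O)/C=C(C)/CC[C@@H]1[C@@]2(C)CCCC(C)(C)[C@@H]2CC=C1C | intermediate
5 | allyl (13E)-6-oxolabda-7,13-dien-15-oate | C=CCOC(=O)/C=C(C)/CC[C@@H]1[C@@]2(C)CCCC(C)(C)[C@@H]2C(=O)C=C1C | intermediate
6 | allyl (13E)-6-(3-methylbutanoyloxy)labda-6,8,13-trien-15-oate | C=CCOC(=O)/C=C(C)/CCC1=C(C)C=C(OC(=O)CC(C)C)[C@H]2C(C)(C)CCC[C@]12C | intermediate
7 | allyl (13E)-7α-(3-methylbutanoyloxy)-6-oxolabda-8,13-dien-15-oate | O=C1[C@@H](OC(=O)CC(C)C)C(C)=C(CC/C(C)=C/C(=O)OCC=C)[C@@]2(C)CCCC(C)(C)[C@H]12 | intermediate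
8 | allyl (13E)-6β-hydroxy-7α-(3-methylbutanoyloxy)labda-8,13-dien-15-oate | O[C@@H]1[C@@H](OC(=O)CC(C)C)C(C)=C(CC/C(C)=C/C(=O)OCC=C)[C@@]2(C)CCCC(C)(C)[C@H]12 | intermediate
9 | allyl (13E)-6β-acetoxy-7α-(3-methylbutanoyloxy)labda-8,13-dien-15-oate | CC(=O)O[C@@H]1[C@@H](OC(=O)CC(C)C)C(C)=C(CC/C(C)=C/C(=O)OCC=C)[C@@]2(C)CCCC(C)(C)[C@H]12 | intermediate
10 | (13E)-6β-acetoxy-7α-(3-methylbutanoyloxy)labda-8,13-dien-15-oic acid, (5S,6S,7S,10S), CNP0328312.2 | CC(=O)O[C@@H]1[C@@H](OC(=O)CC(C)C)C(C)=C(CC/C(C)=C/C(=O)O)[C@@]2(C)CCCC(C)(C)[C@H]12 | target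

**Step count**
Total steps: 9. Longest linear sequence: 9.

**Steps most likely to fail**

Step 6, the new anodic acyloxy shift. The radical cation may lose a proton from C11 or C17 and end as a 7,9(11)-dien-6-one, may be captured at C9, or the dienol ester may simply hydrolyse back to 5. The fallback uses known enolate chemistry, sets out from 5 and comes back at 7. Enone 5 is deprotonated with KN(SiMe3)2 (1.0 equiv, THF, −78 to 0 °C, equilibrating) to the extended potassium 6-oxido-6,8-dienolate F3. This is hydroxylated at C7 from the open α-face with 2-(phenylsulfonyl)-3-phenyloxaziridine at −78 °C and quenched with NH4Cl to give allyl (13E)-7α-hydroxy-6-oxolabda-8,13-dien-15-oate F4. F4 is then esterified with isovaleric anhydride, DMAP and Et3N in CH2Cl2 to give 7.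

Step 3, regioselective dehydration. The acid may give too much of the tetrasubstituted 8(9)-ene or leave exocyclic alkene. The fallback separates elimination from alkene placement, sets out from 3 and comes back at 4. Alcohol 3 is dehydrated with SOCl2 and pyridine in CH2Cl2 at −78 °C, where anti-elimination through the methyl group gives allyl (13E)-labda-8(17),13-dien-15-oate F1. The exocyclic double bond is then moved into the ring with catalytic PdCl2(MeCN)2 (divalent palladium, allylic C–H activation at the unhindered C7 methylene) in CH2Cl2 at rt to 40 °C, giving 4.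

Step 4, allylic oxidation at C6. The chromium reagent may instead take the tertiary allylic H-9 and deliver the transposed 8-en-7-one, or give poor conversion. The fallback replaces the stoichiometric metal-oxo oxidant by a catalytic hydrogen-atom-transfer process at an anode, sets out from 4 and comes back at 5. Alkene 4 is electrolysed with tetrachloro-N-hydroxyphthalimide (20 mol%), pyridine, t-BuOOH and LiClO4 in acetone at a reticulated vitreous carbon anode under constant current. The N-oxyl radical abstracts an allylic hydrogen at C6, the allyl radical couples with t-BuOO• to give allyl (13E)-6α-(tert-butylperoxy)labda-7,13-dien-15-oate F2, and this loses tert-butanol under the pyridine buffer to give 5. The same H-9 competition is possible here, so the two methods should be compared on a small scale first.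

**Further compounds**
F1 | step 3 | allyl (13E)-labda-8(17),13-dien-15-oate | C=CCOC(=O)/C=C(C)/CC[C@@H]1[C@@]2(C)CCCC(C)(C)[C@@H]2CCC1=C
F2 | step 4 | allyl (13E)-6α-(tert-butylperoxy)labda-7,13-dien-15-oate | C=CCOC(=O)/C=C(C)/CC[C@@H]1[C@@]2(C)CCCC(C)(C)[C@@H]2[C@@H](OOC(C)(C)C)C=C1C
F3 | step 6 | potassium (13E)-15-allyloxy-15-oxolabda-6,8,13-trien-6-olate | C=CCOC(=O)/C=C(C)/CCC1=C(C)C=C([O-])[C@H]2C(C)(C)CCC[C@]12C.[K+]
F4 | step 6 | allyl (13E)-7α-hydroxy-6-oxolabda-8,13-dien-15-oate | O=C1[C@@H](O)C(C)=C(CC/C(C)=C/C(=O)OCC=C)[C@@]2(C)CCCC(C)(C)[C@H]12
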